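**Retrosynthetic overview**
- The last bond made is the C2′–O bond of the side chain, by an enantioselective ene-type oxygenation of the 7-prenyl group of the bis(indolyl)dimethoxyquinone (the O,O-dimethyl ether of demethylasterriquinone B1).
- The two quinone C–OMe bonds come from double methoxide addition–elimination on the 3,6-bis(indolyl)-2,5-dichloroquinone.
- The two indole C3–quinone bonds come from successive acid-promoted conjugate addition and re-oxidation on 2,5-dichloro-1,4-benzoquinone, first with 2-(1,1-dimethylallyl)indole (indole A), then with 7-prenylindole (indole B).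
- Indole A comes from indole and B-prenyl-9-BBN (made from 1,1-dimethylallene); indole B comes from 7-bromoindole and prenyl bromide.
- No ring is built: both indole nuclei and the quinone ring are bought; the quinone is joined to indole A first and to indole B second.

Assumption: the sense of induction of the new step 6 cannot be predicted with certainty. Both mirror images of the phosphoric acid are commercial; the first run (Mosher ester analysis) shows which one delivers the drawn configuration.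

**Step 1**
Reactants: 1 indole; 2 3-methylbuta-1,2-diene
Product: 5 2-(2-methylbut-3-en-2-yl)-1H-indole, via B-prenyl-9-BBN 3 (not isolated), via 3-chloroindole 4 (not isolated)
Conditions: 2, 9-BBN, THF, 0 °C→rt (gives 3); 1, t-BuOCl, Et3N, THF, −78 °C (gives 4); then add 3, −78 °C→rt; H2O
Reagents that add atoms: none
Why: C3-chlorination gives 4, whose 3H-tautomer binds borane 3 at nitrogen so that the prenyl group is delivered to C2 through a six-membered allylboration transition state with allyl inversion (hence the 1,1-dimethylallyl group), and loss of HCl restores the indole (chloroindolenine/allylborane reverse prenylation).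

**Step 2**
Reactants: 6 7-bromo-1H-indole; 7 1-bromo-3-methylbut-2-ene (prenyl bromide)
Product: 9 7-(3-methylbut-2-en-1-yl)-1H-indole, via 7-lithio-1-potassioindole 8 (not isolated)
Conditions: KH, THF, 0 °C; t-BuLi (2.1 equiv), −78 °C; then 7 (1.0 equiv), −78→0 °C; aq. NH4Cl
Reagents that add atoms: none
Why: KH masks the N–H as its potassium salt, bromine–lithium exchange then gives the C7 aryllithium 8, and this far more reactive carbanion is alkylated at the primary carbon of prenyl bromide (SN2 alkylation of an aryllithium).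

**Step 3**
Reactants: 5 2-(2-methylbut-3-en-2-yl)-1H-indole; 10 2,5-dichloro-1,4-benzoquinone
Product: 12 2,5-dichloro-3-[2-(2-methylbut-3-en-2-yl)-1H-indol-3-yl]cyclohexa-2,5-diene-1,4-dione, via dichlorohydroquinone adduct 11 (not isolated)
Conditions: AcOH, 25 °C; then DDQ (2,3-dichloro-5,6-dicyano-1,4-benzoquinone, 1.0 equiv), THF, 0 °C
Reagents that add atoms: none
Why: Acid-promoted conjugate (Michael) addition of the nucleophilic indole C3 to a C–H position of the quinone gives hydroquinone 11, which DDQ dehydrogenates back to the quinone; acetic acid is mild enough for the acid-sensitive 2-tert-alkylindole.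

**Step 4**
Reactants: 12 2,5-dichloro-3-[2-(2-methylbut-3-en-2-yl)-1H-indol-3-yl]cyclohexa-2,5-diene-1,4-dione; 9 7-(3-methylbut-2-en-1-yl)-1H-indole
Product: 14 2,5-dichloro-3-[2-(2-methylbut-3-en-2-yl)-1H-indol-3-yl]-6-[7-(3-methylbut-2-en-1-yl)-1H-indol-3-yl]cyclohexa-2,5-diene-1,4-dione, via bis(indolyl)dichlorohydroquinone 13 (not isolated)
Conditions: H2SO4 (cat.), THF, 0→25 °C; then DDQ (1.0 equiv), 0 °C
Reagents that add atoms: none
Why: The only remaining quinone C–H position is para to the first indolyl group, so a second acid-promoted conjugate addition and DDQ re-oxidation fixes the 3,6-bis(indolyl) pattern; anhydrous catalytic acid at room temperature leaves both prenyl-type alkenes intact.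

**Step 5**
Reactants: 14 2,5-dichloro-3-[2-(2-methylbut-3-en-2-yl)-1H-indol-3-yl]-6-[7-(3-methylbut-2-en-1-yl)-1H-indol-3-yl]cyclohexa-2,5-diene-1,4-dione
Product: 15 2,5-dimethoxy-3-[2-(2-methylbut-3-en-2-yl)-1H-indol-3-yl]-6-[7-(3-methylbut-2-en-1-yl)-1H-indol-3-yl]cyclohexa-2,5-diene-1,4-dione
Conditions: NaOMe (8 equiv), dry MeOH/THF, 50 °C; aq. NH4Cl
Reagents that add atoms: sodium methoxide, [Na+].[O-]C
Why: Each C–Cl is a vinylogous acid chloride, so methoxide replaces it by addition–elimination (nucleophilic vinylic substitution) and forms both C–OMe bonds; water is excluded so the reaction stops at the dimethyl ether.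

**Step 6**
Reactants: 15 2,5-dimethoxy-3-[2-(2-methylbut-3-en-2-yl)-1H-indol-3-yl]-6-[7-(3-methylbut-2-en-1-yl)-1H-indol-3-yl]cyclohexa-2,5-diene-1,4-dione
Product: 18 3-[7-[(2R)-2-hydroxy-3-methylbut-3-en-1-yl]-1H-indol-3-yl]-2,5-dimethoxy-6-[2-(2-methylbut-3-en-2-yl)-1H-indol-3-yl]cyclohexa-2,5-diene-1,4-dione (the target), via alkoxyamine 16 (not isolated), via hydroquinone alcohol 17 (not isolated)
Conditions: 4-acetamido-2,2,6,6-tetramethyl-1-oxopiperidin-1-ium tetrafluoroborate (1.3 equiv), 3,3′-bis(2,4,6-triisopropylphenyl)-1,1′-binaphthyl-2,2′-diyl hydrogen phosphate (10 mol %, the enantiomer that delivers the (R)-alcohol), Na2CO3 (solid), toluene, 0 °C; then Zn dust, AcOH/THF/H2O, 45 °C; then air, EtOAc/aq. NaHCO3, 25 °C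
Reagents that add atoms: 4-acetamido-2,2,6,6-tetramethyl-1-oxopiperidin-1-ium tetrafluoroborate, CC(=O)NC1CC(C)(C)[N+](=O)C(C)(C)C1.F[B-](F)(F)F
Why: Proposed new method: a catalytic enantioselective oxoammonium ene-type oxygenation under chiral-anion phase transfer. The toluene-insoluble oxoammonium salt enters solution only as its ion pair with the lipophilic chiral phosphate, which is anchored by a hydrogen bond to the indole N1–H next to the C7 prenyl group. The N=O oxygen bonds to the less substituted alkene carbon C2′ from one face (Re-face attack gives R) while a methyl hydrogen is transferred and the double bond moves to C3′=C4′, giving 16; Na2CO3 regenerates the phosphate. The monosubstituted vinyl group and the push–pull indolylquinone alkenes are too electron-poor or hindered to react. Zinc then cleaves the N–O bond (and reduces the quinone to 17), and air restores the quinone. The closest known reactions are the racemic ene-like addition of oxoammonium salts to trisubstituted alkenes and chiral-phosphate phase-transfer catalysis with insoluble cationic oxidants.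

**Compound list**
1 | indole (1H-indole) | c1ccc2[nH]ccc2c1 | starting material
2 | 3-methylbuta-1,2-diene (1,1-dimethylallene) | CC(C)=C=C | starting material
3 | 9-(3-methylbut-2-en-1-yl)-9-borabicyclo[3.3.1]nonane (B-prenyl-9-BBN) | CC(C)=CCB1C2CCCC1CCC2 | intermediate
4 | 3-chloro-1H-indole | Clc1c[nH]c2ccccc12 | intermediate
5 | 2-(2-methylbut-3-en-2-yl)-1H-indole | C=CC(C)(C)c1cc2ccccc2[nH]1 | intermediate
6 | 7-bromo-1H-indole | Brc1cccc2cc[nH]c12 | starting material
7 | 1-bromo-3-methylbut-2-ene (prenyl bromide) | CC(C)=CCBr | starting material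
8 | (7-lithioindol-1-yl)potassium | [Li]c1cccc2ccn([K])c12 | intermediate
9 | 7-(3-methylbut-2-en-1-yl)-1H-indole | CC(C)=CCc1cccc2cc[nH]c12 | intermediate
10 | 2,5-dichloro-1,4-benzoquinone | O=C1C=C(Cl)C(=O)C=C1Cl | starting material
11 | 2,5-dichloro-3-[2-(2-methylbut-3-en-2-yl)-1H-indol-3-yl]benzene-1,4-diol | Oc1c(Cl)cc(O)c(Cl)c1-c1c(C(C)(C)C=C)[nH]c2ccccc12 | intermediate
12 | 2,5-dichloro-3-[2-(2-methylbut-3-en-2-yl)-1H-indol-3-yl]cyclohexa-2,5-diene-1,4-dione | O=C1C(Cl)=CC(=O)C(Cl)=C1c1c(C(C)(C)C=C)[nH]c2ccccc12 | intermediate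
13 | 2,5-dichloro-3-[2-(2-methylbut-3-en-2-yl)-1H-indol-3-yl]-6-[7-(3-methylbut-2-en-1-yl)-1H-indol-3-yl]benzene-1,4-diol | Oc1c(Cl)c(-c2c[nH]c3c(CC=C(C)C)cccc23)c(O)c(Cl)c1-c1c(C(C)(C)C=C)[nH]c2ccccc12 | intermediate
14 | 2,5-dichloro-3-[2-(2-methylbut-3-en-2-yl)-1H-indol-3-yl]-6-[7-(3-methylbut-2-en-1-yl)-1H-indol-3-yl]cyclohexa-2,5-diene-1,4-dione | O=C1C(Cl)=C(c2c[nH]c3c(CC=C(C)C)cccc23)C(=O)C(Cl)=C1c1c(C(C)(C)C=C)[nH]c2ccccc12 | intermediate
15 | 2,5-dimethoxy-3-[2-(2-methylbut-3-en-2-yl)-1H-indol-3-yl]-6-[7-(3-methylbut-2-en-1-yl)-1H-indol-3-yl]cyclohexa-2,5-diene-1,4-dione | C=CC(C)(C)c1[nH]c2ccccc2c1C1=C(OC)C(=O)C(c2c[nH]c3c(CC=C(C)C)cccc23)=C(OC)C1=O | intermediate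
16 | 3-[7-[(2R)-2-[(4-acetamido-2,2,6,6-tetramethylpiperidin-1-yl)oxy]-3-methylbut-3-en-1-yl]-1H-indol-3-yl]-2,5-dimethoxy-6-[2-(2-methylbut-3-en-2-yl)-1H-indol-3-yl]cyclohexa-2,5-diene-1,4-dione | C=CC(C)(C)c1[nH]c2ccccc2c1C1=C(OC)C(=O)C(c2c[nH]c3c(C[C@@H](ON4C(C)(C)CC(NC(C)=O)CC4(C)C)C(=C)C)cccc23)=C(OC)C1=O | intermediate
17 | 2,5-dimethoxy-3-[2-(2-methylbut-3-en-2-yl)-1H-indol-3-yl]-6-[7-[(2R)-2-hydroxy-3-methylbut-3-en-1-yl]-1H-indol-3-yl]benzene-1,4-diol | C=CC(C)(C)c1[nH]c2ccccc2c1-c1c(OC)c(O)c(-c2c[nH]c3c(C[C@@H](O)C(=C)C)cccc23)c(OC)c1O | intermediate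
18 | 3-[7-[(2R)-2-hydroxy-3-methylbut-3-en-1-yl]-1H-indol-3-yl]-2,5-dimethoxy-6-[2-(2-methylbut-3-en-2-yl)-1H-indol-3-yl]cyclohexa-2,5-diene-1,4-dione | C=CC(C)(C)c1[nH]c2ccccc2c1C1=C(OC)C(=O)C(c2c[nH]c3c(C[C@@H](O)C(=C)C)cccc23)=C(OC)C1=O | target

**Total step count:** 6
**Longest linear sequence:** 5 steps (steps 1, 3, 4, 5, 6; step 2 joins at step 4)

**Three steps most likely to fail**

Step 6 (the new step). The risks are low enantioselectivity and competing oxidation of the indoles or the benzylic CH2. The fallback uses known chemistry, sets out from 15 and comes back at 18. Compound 15 is epoxidised at the trisubstituted prenyl alkene by Shi epoxidation with the D-fructose-derived ketone 1,2:4,5-di-O-isopropylidene-β-D-erythro-hexo-2,3-diulo-2,6-pyranose (30 mol %), KHSO5 (as 2KHSO5·KHSO4·K2SO4), K2CO3, Bu4NHSO4, MeCN/dimethoxymethane/aq. Na2B4O7 buffer, 0 °C. This gives 3-[7-[[(2R)-3,3-dimethyloxiran-2-yl]methyl]-1H-indol-3-yl]-2,5-dimethoxy-6-[2-(2-methylbut-3-en-2-yl)-1H-indol-3-yl]cyclohexa-2,5-diene-1,4-dione F1; the dioxirane sets the C2′–O bond and, by analogy with other trisubstituted alkenes, this ketone should give the (R)-epoxide. The epoxide is then opened at its tertiary carbon and a methyl proton removed with Me3SiOTf/DBU in toluene, −78→0 °C, which leaves the C2′–O bond untouched and gives 2,5-dimethoxy-3-[2-(2-methylbut-3-en-2-yl)-1H-indol-3-yl]-6-[7-[(2R)-3-methyl-2-(trimethylsilyloxy)but-3-en-1-yl]-1H-indol-3-yl]cyclohexa-2,5-diene-1,4-dione F2. Dilute aqueous citric acid in THF removes the silyl group and gives 18.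

Step 5. The risks are incomplete double substitution on the hindered, donor-deactivated chloroquinone and partial hydrolysis. The fallback sets out from 14 and comes back at 15. Both chlorides are hydrolysed with 10 % aq. NaOH in MeOH at reflux to 2,5-dihydroxy-3-[2-(2-methylbut-3-en-2-yl)-1H-indol-3-yl]-6-[7-(3-methylbut-2-en-1-yl)-1H-indol-3-yl]cyclohexa-2,5-diene-1,4-dione (demethylasterriquinone B1) F3. Its two acidic vinylogous-acid hydroxyls are then O-methylated with Me3SiCHN2 in MeOH/toluene at 0 °C to give 15.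

Step 4. The risks are that mono-indolylquinone 12 is too deactivated and shielded to accept a second indole, and that the mineral acid harms the prenyl group. The fallback reverses the order of fragment union, sets out from 9 and 10, and comes back at 13. Compounds 9 and 10 are combined with catalytic HCl in THF at 0 °C to give 2,5-dichloro-3-[7-(3-methylbut-2-en-1-yl)-1H-indol-3-yl]benzene-1,4-diol F4. DDQ oxidises it to 2,5-dichloro-3-[7-(3-methylbut-2-en-1-yl)-1H-indol-3-yl]cyclohexa-2,5-diene-1,4-dione F5. The more electron-rich indole 5 then adds to this quinone in AcOH at 25 °C to give 13, and DDQ gives 14 as in step 4.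

**Further compounds**
F1 | step 6 | 3-[7-[[(2R)-3,3-dimethyloxiran-2-yl]methyl]-1H-indol-3-yl]-2,5-dimethoxy-6-[2-(2-methylbut-3-en-2-yl)-1H-indol-3-yl]cyclohexa-2,5-diene-1,4-dione | C=CC(C)(C)c1[nH]c2ccccc2c1C1=C(OC)C(=O)C(c2c[nH]c3c(C[C@H]4OC4(C)C)cccc23)=C(OC)C1=O
F2 | step 6 | 2,5-dimethoxy-3-[2-(2-methylbut-3-en-2-yl)-1H-indol-3-yl]-6-[7-[(2R)-3-methyl-2-(trimethylsilyloxy)but-3-en-1-yl]-1H-indol-3-yl]cyclohexa-2,5-diene-1,4-dione | C=CC(C)(C)c1[nH]c2ccccc2c1C1=C(OC)C(=O)C(c2c[nH]c3c(C[C@@H](O[Si](C)(C)C)C(=C)C)cccc23)=C(OC)C1=O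
F3 | step 5 | 2,5-dihydroxy-3-[2-(2-methylbut-3-en-2-yl)-1H-indol-3-yl]-6-[7-(3-methylbut-2-en-1-yl)-1H-indol-3-yl]cyclohexa-2,5-diene-1,4-dione (demethylasterriquinone B1) | C=CC(C)(C)c1[nH]c2ccccc2c1C1=C(O)C(=O)C(c2c[nH]c3c(CC=C(C)C)cccc23)=C(O)C1=O
F4 | step 4 | 2,5-dichloro-3-[7-(3-methylbut-2-en-1-yl)-1H-indol-3-yl]benzene-1,4-diol | Oc1c(Cl)cc(O)c(Cl)c1-c1c[nH]c2c(CC=C(C)C)cccc12
F5 | step 4 | 2,5-dichloro-3-[7-(3-methylbut-2-en-1-yl)-1H-indol-3-yl]cyclohexa-2,5-diene-1,4-dione | O=C1C(Cl)=CC(=O)C(Cl)=C1c1c[nH]c2c(CC=C(C)C)cccc12
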